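**Plan**

1. Benzofuran numbering of the target (O1, C2, C3, C3a, C4–C7, C7a) is used for all intermediates. Retrosynthetic cuts, in order: the C6–C(styryl) bond (Suzuki–Miyaura, C6–B from C6–H). The benzo ring is then taken back to the cyclohexane-1,3-dione oxidation level. O1–C2 is cut and C2 re-bonded to C3a, which turns the dihydrofuran into a spiro-cyclopropane C2–C3–C3a. Finally C3a–C2 and C3a–C3 are cut to a dione carbene and the alkene of oxyresveratrol.
2. Forward order of rings: cyclopropane (carbene + stilbene), then the five-membered O-ring by 3→5 ring expansion, then aromatisation of the six-membered ring, then the C6 styryl arm, then desilylation.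
3. Enabling feature: C2 carries the 2,4-dihydroxyphenyl ring, whose oxygens are ortho/para to C2 and can form a quinone methide. C3 carries the 3,5-dihydroxyphenyl ring, whose oxygens are only meta and cannot. The unit O1–C7a=C3a–C4–OH of the benzo ring is an aromatised cyclohexane-1,3-dione enol. A C2–C3–C3a cyclopropane spiro-fused to that dione is therefore a push–pull system that can break only at C2–C3a and reclose through O1.
4. Switch: four acetates keep the donor off while the strained ring is built and purified. Their removal turns the donor on and starts the ring expansion.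
5. Stereochemistry: C3 comes from the face selection of a chiral Rh(II) catalyst in a stereospecific cyclopropanation of the E-alkene. C2 is re-set trans to C3 by substrate and thermodynamic control in the ring expansion. The E-stilbene comes from an (E)-alkenyl bromide coupled with retention.

Key step: step 4

Assumption: the sense of induction of the chiral Rh(II) catalyst on this alkene class is not known in advance. Whichever catalyst enantiomer favours the (1S,2S)-spirocyclopropane is taken.

**Step 1**
Reactants: 1 oxyresveratrol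
Product: 2 oxyresveratrol tetraacetate
Conditions: Ac2O (6 equiv), pyridine, DMAP (cat.), 0 °C to rt
Reagents that add atoms: acetic anhydride CC(=O)OC(C)=O
Why: Exhaustive O-acylation of the four phenols (nucleophilic acyl substitution) turns the strongly donating OH groups into poor donors, which is what should make the later cyclopropane isolable.

**Step 2**
Reactants: 3 cyclohexane-1,3-dione
Product: 4 2-(phenyl-λ3-iodanylidene)cyclohexane-1,3-dione
Conditions: PhI(OAc)2 (1.0 equiv), KOH (2 equiv), MeOH, 0 °C
Reagents that add atoms: (diacetoxyiodo)benzene CC(=O)OI(OC(C)=O)c1ccccc1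
Why: The acidic C2–H2 of the dione condenses with the iodine(III) diacetate under base to the stabilised β-dicarbonyl iodonium ylide, a standard carbene precursor that loses PhI at or below room temperature.

**Step 3**
Reactants: 2 oxyresveratrol tetraacetate; 4 2-(phenyl-λ3-iodanylidene)cyclohexane-1,3-dione
Product: 5 (1S,2S)-1-(2,4-diacetoxyphenyl)-2-(3,5-diacetoxyphenyl)spiro[2.5]octane-4,8-dione
Conditions: Rh2(TCPTTL)4 (2 mol %, enantiomer chosen for the required alkene face), 4 (2 equiv, in portions), CH2Cl2, 0 °C to rt, dark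
Reagents that add atoms: none
Why: Proposed new method: Rh(II) takes up the ylide carbon with loss of PhI to give an electrophilic diacyl carbene that adds to the only C=C bond of 2 in a concerted, asynchronous [2+1] step, so the E geometry is copied into the trans relationship and the choice of alkene face inside the chiral cavity of the catalyst fixes C3 (and provisionally C2); the four acetates leave both aryl rings too poor as donors for a zwitterionic O-closure or an in situ rearrangement, so the three-membered ring should survive; the closest known reaction types are the Rh(II)-catalysed cyclopropanation of styrenes with the same dione carbene to isolable spiro[2.5]octane-4,8-diones and the enantioselective Rh(II)- or Cu(I)-bis(oxazoline)-catalysed cyclopropanations with iodonium ylides of malonates and Meldrum's acid, which include 1,2-disubstituted alkenes; new is the pairing of the cyclic dione carbene with an internal diaryl alkene under enantiocontrol.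

**Step 4**
Reactants: 5 (1S,2S)-1-(2,4-diacetoxyphenyl)-2-(3,5-diacetoxyphenyl)spiro[2.5]octane-4,8-dione
Product: 8 (2S,3S)-2-(2,4-dihydroxyphenyl)-3-(3,5-dihydroxyphenyl)-3,5,6,7-tetrahydro-1-benzofuran-4(2H)-one, via tetraphenol cyclopropane 6 (not isolated), via quinone methide enolate 7 (not isolated)
Conditions: K2CO3 (20 mol %), degassed MeOH, 0 °C to rt, short time; neutralised with acidic ion-exchange resin
Reagents that add atoms: none
Why: Proposed new method: base-catalysed methanolysis frees the four phenols, and as soon as the O4' (or O2') phenoxide of the C2 aryl ring exists it pushes into the C2–C3a bond while the 1,3-dione pulls, so this bond breaks heterolytically (strain-releasing retro-1,6-addition) to the quinone methide/dione enolate 7. An enolate oxygen of 7 then adds to the methide carbon C2 in a 5-exo-trig oxa-1,6-addition that restores the arene, which turns the three-membered ring C2–C3–C3a into the five-membered ring O1–C2–C3–C3a–C7a, an anionic Cloke–Wilson rearrangement. The closest known reaction types are the acid-, iodide- or heat-induced Cloke–Wilson ring expansion of 1-arylspiro[2.5]octane-4,8-diones to 2-aryl-tetrahydrobenzofuran-4-ones and the base- or fluoride-triggered opening of 2-(4-hydroxy- or 4-siloxyaryl)cyclopropane-1,1-diesters through p-quinone methides; their union in one phenoxide-triggered rearrangement is what is new. C3 keeps the configuration set in step 3 because none of its bonds is broken, and the new C2 centre is placed trans to the C3 aryl group by 1,2-steric control in the closure, backed by the reversibility of the oxa-addition under base, which should drain any cis isomer to the more stable trans one. Bond selectivity is secured by the substitution pattern: the C3 aryl ring has its oxygens meta to C3 and cannot form a quinone methide, so C3–C3a stays intact, C2–C3 cleavage would leave no stabilised anion, the two enolate oxygens give the same product, and C-closure only regenerates strained 6. Addition of methanol to 7 should be outrun by the intramolecular closure, and low temperature with a short contact time limits loss of H3 from 7.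

**Step 5**
Reactants: 8 (2S,3S)-2-(2,4-dihydroxyphenyl)-3-(3,5-dihydroxyphenyl)-3,5,6,7-tetrahydro-1-benzofuran-4(2H)-one
Product: 9 (2S,3S)-4-(TBSO)-2-[2,4-bis(TBSO)phenyl]-3-[3,5-bis(TBSO)phenyl]-2,3,6,7-tetrahydro-1-benzofuran
Conditions: TBSOTf (7 equiv), Et3N (12 equiv), CH2Cl2, 0 °C to rt
Reagents that add atoms: tert-butyldimethylsilyl triflate CC(C)(C)[Si](C)(C)OS(=O)(=O)C(F)(F)F
Why: Silyl triflate/amine silylates the four phenols and soft-enolises the vinylogous ester (O-silylation, then loss of H5) to the 1-oxy-3-silyloxycyclohexa-1,3-diene, so protection and the set-up for aromatisation are one operation, and loss of H7 instead would give a diene that aromatises to the same arene.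

**Step 6**
Reactants: 9 (2S,3S)-4-(TBSO)-2-[2,4-bis(TBSO)phenyl]-3-[3,5-bis(TBSO)phenyl]-2,3,6,7-tetrahydro-1-benzofuran
Product: 10 (2S,3S)-4-(TBSO)-2-[2,4-bis(TBSO)phenyl]-3-[3,5-bis(TBSO)phenyl]-2,3-dihydro-1-benzofuran
Conditions: DDQ (1.05 equiv), CH2Cl2, −40 to 0 °C
Reagents that add atoms: none
Why: DDQ dehydrogenation takes hydride from C6 of the doubly oxygenated cyclohexadiene to give an arenium-type cation that loses H7 and keeps the silyl ether, and this diene is far easier to oxidise than any other site, so one equivalent at low temperature should leave C2–H and C3–H untouched.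

**Step 7**
Reactants: 10 (2S,3S)-4-(TBSO)-2-[2,4-bis(TBSO)phenyl]-3-[3,5-bis(TBSO)phenyl]-2,3-dihydro-1-benzofuran
Product: 11 6-(pinacolatoboryl) derivative of 10
Conditions: [Ir(OMe)(cod)]2 (2.5 mol %), dtbpy (5 mol %), B2pin2 (1.2 equiv), THF, 70 °C
Reagents that add atoms: bis(pinacolato)diboron CC1(C)OB(OC1(C)C)B1OC(C)(C)C(C)(C)O1
Why: Sterically governed iridium-catalysed aromatic C–H borylation should pick C6–H, the only aryl C–H of 10 without an ortho substituent and the one meta to both ring oxygens (the 5-position of a 1,3-dioxygenated benzene), all others being flanked by OTBS, O1 or a benzylic carbon.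

**Step 8**
Reactants: 12 trans-ferulic acid
Product: 14 (E)-3-[4-(TBSO)-3-methoxyphenyl]prop-2-enoic acid, via bis-silyl ferulate 13 (not isolated)
Conditions: TBSCl (2.4 equiv), imidazole (5 equiv), DMF, rt; then AcOH–THF–H2O, rt
Reagents that add atoms: tert-butyldimethylsilyl chloride CC(C)(C)[Si](C)(C)Cl
Why: Imidazole-promoted silylation covers phenol and acid, and the much more labile silyl ester is hydrolysed selectively under mild aqueous acid while the aryl silyl ether stays.

**Step 9**
Reactants: 14 (E)-3-[4-(TBSO)-3-methoxyphenyl]prop-2-enoic acid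
Product: 15 (E)-[4-(2-bromoethenyl)-2-methoxyphenoxy](tert-butyl)dimethylsilane
Conditions: NBS (1.05 equiv), Et3N (10 mol %), CH2Cl2, rt
Reagents that add atoms: N-bromosuccinimide O=C1CCC(=O)N1Br
Why: The catalytic Hunsdiecker-type bromodecarboxylation of electron-rich cinnamic acids (bromonium attack at the α-carbon, then anti loss of CO2) should give the (E)-β-bromostyrene.

**Step 10**
Reactants: 11 6-(pinacolatoboryl) derivative of 10; 15 (E)-[4-(2-bromoethenyl)-2-methoxyphenoxy](tert-butyl)dimethylsilane
Product: 16 hexa-TBS ether of the target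
Conditions: Pd(dppf)Cl2 (5 mol %), K3PO4 (3 equiv), THF–H2O (10:1), 50 °C, dark
Reagents that add atoms: none
Why: Suzuki–Miyaura sp2–sp2 coupling of an unhindered aryl boronate with an (E)-alkenyl bromide goes with retention of the alkene geometry, and partial loss of phenolic TBS groups under the base would be harmless because the next step removes them all.

**Step 11**
Reactants: 16 hexa-TBS ether of the target
Product: 17 target CNP0136479.1
Conditions: Et3N·3HF (excess), THF, rt, dark, under argon
Reagents that add atoms: none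
Why: Fluoride-driven Si–O cleavage under slightly acidic conditions avoids phenoxides, so the C2–O1 bond, the stilbene, the aryl methyl ether and both stereocentres should be left as they are.

**Compound list**

1 | oxyresveratrol, (E)-4-[2-(3,5-dihydroxyphenyl)ethenyl]benzene-1,3-diol | Oc1ccc(/C=C/c2cc(O)cc(O)c2)c(O)c1 | starting material
2 | oxyresveratrol tetraacetate | CC(=O)Oc1ccc(/C=C/c2cc(OC(C)=O)cc(OC(C)=O)c2)c(OC(C)=O)c1 | intermediate
3 | cyclohexane-1,3-dione | O=C1CCCC(=O)C1 | starting material
4 | 2-(phenyl-λ3-iodanylidene)cyclohexane-1,3-dione (written as zwitterion) | [O-]C1=C([I+]c2ccccc2)C(=O)CCC1 | intermediate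
5 | (1S,2S)-1-(2,4-diacetoxyphenyl)-2-(3,5-diacetoxyphenyl)spiro[2.5]octane-4,8-dione | O=C1CCCC(=O)C12[C@H](c1ccc(OC(C)=O)cc1OC(C)=O)[C@H]2c1cc(OC(C)=O)cc(OC(C)=O)c1 | intermediate
6 | (1S,2S)-1-(2,4-dihydroxyphenyl)-2-(3,5-dihydroxyphenyl)spiro[2.5]octane-4,8-dione (reacts as phenoxide) | O=C1CCCC(=O)C12[C@H](c1ccc(O)cc1O)[C@H]2c1cc(O)cc(O)c1 | intermediate
7 | (S)-2-[1-(3,5-dihydroxyphenyl)-2-(2-hydroxy-4-oxocyclohexa-2,5-dien-1-ylidene)ethyl]-3-hydroxycyclohex-2-en-1-one (neutral form of the quinone methide enolate, methide geometry open) | O=C1CCCC(O)=C1[C@@H](C=C1C=CC(=O)C=C1O)c1cc(O)cc(O)c1 | intermediate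
8 | (2S,3S)-2-(2,4-dihydroxyphenyl)-3-(3,5-dihydroxyphenyl)-3,5,6,7-tetrahydro-1-benzofuran-4(2H)-one | O=C1CCCC2=C1[C@H](c1cc(O)cc(O)c1)[C@@H](c1ccc(O)cc1O)O2 | intermediate
9 | (2S,3S)-4-(TBSO)-2-[2,4-bis(TBSO)phenyl]-3-[3,5-bis(TBSO)phenyl]-2,3,6,7-tetrahydro-1-benzofuran | CC(C)(C)[Si](C)(C)OC1=CCCC2=C1[C@H](c3cc(O[Si](C)(C)C(C)(C)C)cc(O[Si](C)(C)C(C)(C)C)c3)[C@@H](c3ccc(O[Si](C)(C)C(C)(C)C)cc3O[Si](C)(C)C(C)(C)C)O2 | intermediate
10 | (2S,3S)-4-(TBSO)-2-[2,4-bis(TBSO)phenyl]-3-[3,5-bis(TBSO)phenyl]-2,3-dihydro-1-benzofuran | CC(C)(C)[Si](C)(C)Oc1cccc2c1[C@H](c3cc(O[Si](C)(C)C(C)(C)C)cc(O[Si](C)(C)C(C)(C)C)c3)[C@@H](c3ccc(O[Si](C)(C)C(C)(C)C)cc3O[Si](C)(C)C(C)(C)C)O2 | intermediate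
11 | 6-(4,4,5,5-tetramethyl-1,3,2-dioxaborolan-2-yl) derivative of 10 | CC(C)(C)[Si](C)(C)Oc1cc(B4OC(C)(C)C(C)(C)O4)cc2c1[C@H](c3cc(O[Si](C)(C)C(C)(C)C)cc(O[Si](C)(C)C(C)(C)C)c3)[C@@H](c3ccc(O[Si](C)(C)C(C)(C)C)cc3O[Si](C)(C)C(C)(C)C)O2 | intermediate
12 | trans-ferulic acid | COc1cc(/C=C/C(=O)O)ccc1O | starting material
13 | tert-butyldimethylsilyl (E)-3-[4-(TBSO)-3-methoxyphenyl]prop-2-enoate | COc1cc(/C=C/C(=O)O[Si](C)(C)C(C)(C)C)ccc1O[Si](C)(C)C(C)(C)C | intermediate
14 | (E)-3-[4-(TBSO)-3-methoxyphenyl]prop-2-enoic acid | COc1cc(/C=C/C(=O)O)ccc1O[Si](C)(C)C(C)(C)C | intermediate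
15 | (E)-[4-(2-bromoethenyl)-2-methoxyphenoxy](tert-butyl)dimethylsilane | COc1cc(/C=C/Br)ccc1O[Si](C)(C)C(C)(C)C | intermediate
16 | hexa-TBS ether of the target, (2S,3S) | COc1cc(/C=C/c2cc(O[Si](C)(C)C(C)(C)C)c3c(c2)O[C@H](c2ccc(O[Si](C)(C)C(C)(C)C)cc2O[Si](C)(C)C(C)(C)C)[C@H]3c2cc(O[Si](C)(C)C(C)(C)C)cc(O[Si](C)(C)C(C)(C)C)c2)ccc1O[Si](C)(C)C(C)(C)C | intermediate
17 | CNP0136479.1, (2S,3S)-2-(2,4-dihydroxyphenyl)-3-(3,5-dihydroxyphenyl)-6-[(E)-2-(4-hydroxy-3-methoxyphenyl)ethenyl]-2,3-dihydro-1-benzofuran-4-ol | COc1cc(/C=C/c2cc(O)c3c(c2)O[C@H](c2ccc(O)cc2O)[C@H]3c2cc(O)cc(O)c2)ccc1O | target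

**Total step count:** 11. **Longest linear sequence:** 8 (steps 1, 3, 4, 5, 6, 7, 10, 11, from 1).

**Steps most likely to fail**

- **Step 3.**
  - What may go wrong: carbene transfer to a hindered internal diaryl alkene may be slow, so the ylide decomposes on its own. Discrimination of the two alkene faces may also be insufficient.
  - Fallback, from 3 and 2, back at 5: chirality is obtained by resolution instead of catalysis. Regitz diazo transfer on 3 (4-acetamidobenzenesulfonyl azide, Et3N, MeCN) would give 2-diazocyclohexane-1,3-dione F1. F1 is added slowly to 2 with the robust achiral catalyst Rh2(esp)2 in warm 1,2-dichloroethane. This would give the racemic trans-cyclopropane, that is 5 together with its (1R,2R)-enantiomer F2. The two are separated by preparative supercritical-fluid chromatography on a polysaccharide chiral stationary phase.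
- **Step 4.**
  - What may go wrong: methanol may trap the quinone methide. The opened intermediate may lose H3 and tautomerise to a hydroxystilbene, which erases C3. Methoxide may cleave the non-enolisable dione in a retro-Claisen reaction.
  - Fallback, from 5, back at 8: the order is reversed and the activation is changed from phenoxide push to carbonyl pull. The known Brønsted-acid-catalysed Cloke–Wilson ring expansion (TsOH·H2O cat., CH2Cl2, rt to 40 °C) is run with the acetates in place. The 2,4-diacetoxyphenyl-substituted carbon still gives the better benzylic cation than the 3,5-isomer. The product would be (2S,3S)-2-(2,4-diacetoxyphenyl)-3-(3,5-diacetoxyphenyl)-3,5,6,7-tetrahydro-1-benzofuran-4(2H)-one F3. Its acetates are then removed with methanolic HCl at rt.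
- **Step 6.**
  - What may go wrong: DDQ may abstract hydride at C2–H, a 2,4-dioxygenated benzylic ether position, followed by loss of H3. This over-oxidises the ring to the flat benzofuran and loses both stereocentres. The C4 silyl group may also be lost.
  - Fallback, from 9, back at 10: the hydride acceptor is replaced by a Saegusa–Ito dehydrosilylation (Pd(OAc)2 10 mol %, O2, DMSO, rt), which acts only at the silyl enol ether. It would give the cross-conjugated (2S,3S)-2,3-dihydro-1-benzofuran-4(7H)-one F4. F4 tautomerises at once to (2S,3S)-2-[2,4-bis(TBSO)phenyl]-3-[3,5-bis(TBSO)phenyl]-2,3-dihydro-1-benzofuran-4-ol F5. Silylation of F5 (TBSCl, imidazole, DMF) leads to 10.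

**Further compounds**

F1 | step 3 | 2-diazocyclohexane-1,3-dione | O=C1CCCC(=O)C1=[N+]=[N-]
F2 | step 3 | (1R,2R)-1-(2,4-diacetoxyphenyl)-2-(3,5-diacetoxyphenyl)spiro[2.5]octane-4,8-dione | O=C1CCCC(=O)C12[C@@H](c1ccc(OC(C)=O)cc1OC(C)=O)[C@@H]2c1cc(OC(C)=O)cc(OC(C)=O)c1
F3 | step 4 | (2S,3S)-2-(2,4-diacetoxyphenyl)-3-(3,5-diacetoxyphenyl)-3,5,6,7-tetrahydro-1-benzofuran-4(2H)-one | O=C1CCCC2=C1[C@H](c1cc(OC(C)=O)cc(OC(C)=O)c1)[C@@H](c1ccc(OC(C)=O)cc1OC(C)=O)O2
F4 | step 6 | (2S,3S)-2-[2,4-bis(TBSO)phenyl]-3-[3,5-bis(TBSO)phenyl]-2,3-dihydro-1-benzofuran-4(7H)-one | O=C1C=CCC2=C1[C@H](c3cc(O[Si](C)(C)C(C)(C)C)cc(O[Si](C)(C)C(C)(C)C)c3)[C@@H](c3ccc(O[Si](C)(C)C(C)(C)C)cc3O[Si](C)(C)C(C)(C)C)O2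
F5 | step 6 | (2S,3S)-2-[2,4-bis(TBSO)phenyl]-3-[3,5-bis(TBSO)phenyl]-2,3-dihydro-1-benzofuran-4-ol | Oc1cccc2c1[C@H](c3cc(O[Si](C)(C)C(C)(C)C)cc(O[Si](C)(C)C(C)(C)C)c3)[C@@H](c3ccc(O[Si](C)(C)C(C)(C)C)cc3O[Si](C)(C)C(C)(C)C)O2
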